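The route rests on cutting ring C (the pyranone) at C2–C3 and O1–C8a, which excises C2–O1 as one molecule of formaldehyde. The key step exploits the two positions that flank the C4 ketone: C3, the oxygenated α-carbon bearing ring B, is a latent enolate, and C8a of ring A, ortho to the C4 acyl group, becomes an SNAr site when it carries fluorine. In one flask, a Sc(OTf)3-catalysed enantioselective hydroxymethylation of a (Z)-silyl enol ether sets the C3 stereocentre, and the new primary alkoxide then displaces fluoride to close ring C. The precursor is the enol silane of a fully MOM-protected 2-fluoroaryl benzoin ether.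

Key step: step 11

Remarks on the chemistry:
- Locants O1, C2, C3, C4, C4a, C5–C8, C8a follow chroman-4-one numbering; ring A is the benzo ring, ring B the 3-aryl ring, ring C the pyranone.
- MOM = methoxymethyl; prenyl = 3-methylbut-2-en-1-yl; ArA = 6-fluoro-2,4-bis(methoxymethoxy)-3-prenylphenyl; ArB = 2-methoxy-4-(methoxymethoxy)-3-prenylphenyl.
- Assumption: the facial selectivity of the Sc(OTf)3/bipyridine catalyst on this fully substituted enol silane is extrapolated from simpler (Z)-silicon enolates. The two enantiomers of the ligand are equally available; a correlation experiment settles the choice for step 11.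

Step 1
Reactants: 1 5-fluorobenzene-1,3-diol
Product: 2 5-fluoro-2-iodobenzene-1,3-diol
Conditions: I2, NaHCO3, H2O, 0 °C → rt
Reagents that add atoms: iodine, II
Why: Electrophilic aromatic iodination of a resorcinol under aqueous bicarbonate conditions is expected to go to C2 between the two hydroxyl groups, a position that here is also para to fluorine.

Step 2
Reactants: 2 5-fluoro-2-iodobenzene-1,3-diol
Product: 3 5-fluoro-2-iodo-1,3-bis(methoxymethoxy)benzene
Conditions: MOMCl, i-Pr2NEt, CH2Cl2, 0 °C → rt
Reagents that add atoms: chloromethyl methyl ether, COCCl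
Why: O-Alkylation of both phenols (MOM acetal protection) should proceed cleanly and supplies the ortho-directing groups needed in step 4.

Step 3
Reactants: 3 5-fluoro-2-iodo-1,3-bis(methoxymethoxy)benzene
Product: 5 5-fluoro-1,3-bis(methoxymethoxy)-2-(3-methylbut-2-en-1-yl)benzene, via aryllithium 4 (not isolated)
Conditions: n-BuLi, THF, −78 °C; CuI (10 mol %), prenyl bromide, −78 → 0 °C
Reagents that add atoms: prenyl bromide (1-bromo-3-methylbut-2-ene), CC(C)=CCBr
Why: Iodine–lithium exchange places the metal unambiguously between the two OMOM groups, and copper-catalysed SN2 allylation with prenyl bromide should give the linear prenyl arene.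

Step 4
Reactants: 5 5-fluoro-1,3-bis(methoxymethoxy)-2-(3-methylbut-2-en-1-yl)benzene
Product: 8 6-fluoro-2,4-bis(methoxymethoxy)-3-(3-methylbut-2-en-1-yl)benzaldehyde (ArA–CHO), via aryllithium 6 (not isolated), via hemiaminal alkoxide 7 (not isolated)
Conditions: n-BuLi, THF, −78 °C; DMF, −78 °C; then H2O
Reagents that add atoms: N,N-dimethylformamide, CN(C)C=O
Why: Directed ortho-metalation can only occur at the two equivalent ring positions flanked by F and OMOM, and formylation with DMF at −78 °C should outrun loss of LiF to an aryne.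

Step 5
Reactants: 9 4-hydroxy-2-methoxybenzaldehyde
Product: 10 2-methoxy-4-(methoxymethoxy)benzaldehyde
Conditions: MOMCl, i-Pr2NEt, CH2Cl2, 0 °C → rt
Reagents that add atoms: chloromethyl methyl ether, COCCl
Why: MOM protection of the single phenol is a routine O-alkylation and installs the second ortho-directing group for step 6.

Step 6
Reactants: 10 2-methoxy-4-(methoxymethoxy)benzaldehyde
Product: 14 2-methoxy-4-(methoxymethoxy)-3-(3-methylbut-2-en-1-yl)benzaldehyde (ArB–CHO), via amino alkoxide 11 (not isolated), via lithiated amino alkoxide 12 (not isolated), via prenylated amino alkoxide 13 (not isolated)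
Conditions: lithium 4-methylpiperazin-1-ide (1-methylpiperazine, n-BuLi), THF, −20 °C; s-BuLi, TMEDA, −78 → −40 °C; CuI (10 mol %), prenyl bromide, −78 → 0 °C; then H2O
Reagents that add atoms: prenyl bromide (1-bromo-3-methylbut-2-ene), CC(C)=CCBr
Why: Comins in situ protection masks the aldehyde as a weakly directing α-amino alkoxide, so directed ortho-metalation should occur at C3 between OMe and OMOM, followed by copper-catalysed SN2 allylation and release of the aldehyde on aqueous work-up.

Step 7
Reactants: 14 2-methoxy-4-(methoxymethoxy)-3-(3-methylbut-2-en-1-yl)benzaldehyde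
Product: 16 tributyl[(methoxymethoxy)(ArB)methyl]stannane (racemic), via hydroxystannane 15 (not isolated)
Conditions: Bu3SnLi (Bu3SnH, LDA), THF, −78 °C; aq. NH4Cl; crude, MOMCl, i-Pr2NEt, CH2Cl2, 0 °C → rt
Reagents that add atoms: tributylstannane, CCCC[SnH](CCCC)CCCC; chloromethyl methyl ether, COCCl
Why: Still's α-alkoxystannane synthesis, in which the stannyl anion adds 1,2 to the aldehyde and the labile α-hydroxystannane is capped at once as its MOM ether; the stereocentre is racemic and is erased later.

Step 8
Reactants: 16 tributyl[(methoxymethoxy)(ArB)methyl]stannane; 8 6-fluoro-2,4-bis(methoxymethoxy)-3-(3-methylbut-2-en-1-yl)benzaldehyde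
Product: 18 1-(ArA)-2-(methoxymethoxy)-2-(ArB)ethan-1-ol (mixture of racemic diastereomers), via alkoxybenzyllithium 17 (not isolated)
Conditions: n-BuLi, THF, −78 °C; then 8, −78 °C; H2O
Reagents that add atoms: none
Why: Tin–lithium exchange gives the α-alkoxybenzyllithium, which should add 1,2 to the non-enolisable aldehyde at −78 °C before a Wittig rearrangement can occur; both new stereocentres are destroyed in steps 9 and 10.

Step 9
Reactants: 18 1-(ArA)-2-(methoxymethoxy)-2-(ArB)ethan-1-ol
Product: 19 1-(ArA)-2-(methoxymethoxy)-2-(ArB)ethan-1-one (racemic)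
Conditions: Dess–Martin periodinane, CH2Cl2, 0 °C → rt
Reagents that add atoms: none
Why: Dess–Martin oxidation of the hindered benzylic alcohol is mild enough to leave the MOM ethers and both prenyl groups untouched.

Step 10
Reactants: 19 1-(ArA)-2-(methoxymethoxy)-2-(ArB)ethan-1-one
Product: 21 (Z)-[1-(ArA)-2-(methoxymethoxy)-2-(ArB)ethenyl]oxytrimethylsilane (OTMS and OMOM cis), via lithium enolate 20 (not isolated)
Conditions: LiHMDS, TMSCl, THF, −78 → 0 °C (in situ quench); non-aqueous work-up
Reagents that add atoms: chlorotrimethylsilane, C[Si](C)(C)Cl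
Why: Kinetic enolisation at the only α-hydrogen with internal silyl trapping should give the O-silyl enol ether, and chelation of lithium between the enolate oxygen and the α-OMOM group should fix the (Z) geometry.

Step 11
Reactants: 21 (Z)-[1-(ArA)-2-(methoxymethoxy)-2-(ArB)ethenyl]oxytrimethylsilane
Product: 23 (3R)-3-[2-methoxy-4-(methoxymethoxy)-3-(3-methylbut-2-en-1-yl)phenyl]-3,5,7-tris(methoxymethoxy)-6-(3-methylbut-2-en-1-yl)chroman-4-one, via hydroxymethyl ketone 22 (not isolated)
Conditions: Sc(OTf)3 (10 mol %), C2-symmetric 6,6′-bis(1-hydroxy-2,2-dimethylpropyl)-2,2′-bipyridine (12 mol %) of the required handedness, aq. HCHO, DME, −20 °C; then Cs2CO3, DMSO, 25 → 40 °C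
Reagents that add atoms: formaldehyde, C=O
Why: The chiral Sc(OTf)3–bipyridine diol complex binds formaldehyde in the aqueous medium and the (Z)-enol silane attacks it through an open transition state at C3, forming the C2–C3 bond and the quaternary C3 stereocentre (22); Cs2CO3 then converts the new primary alcohol into an alkoxide that adds to C8a, the fluorine-bearing carbon ortho to the C4 ketone, and expels fluoride from the Meisenheimer intermediate to form the O1–C8a bond. The closest known reactions are the catalytic enantioselective hydroxymethylation of silicon enolates with aqueous formaldehyde (a Mukaiyama aldol) and the intramolecular SNAr closure of 2-fluoroaryl ketones to chroman-4-ones. Ring C is the only ring closed, as a six-membered ring by addition–elimination, formally a 6-endo-trig attack on the vinylogous acyl fluoride C4(=O)–C4a=C8a–F with the negative charge taken up by the C4 carbonyl. The C3 configuration is set by the catalyst, which distinguishes the two faces of an enol silane whose single (Z) geometry fixes the positions of ring B and OMOM, and the ligand enantiomer is chosen to give (R). The step needs C–C bond formation only at C3 (the sole nucleophilic carbon), displacement only at C8a (the only leaving group and a six-membered closure) and preservation of the new stereocentre. The last is secured because C3 carries no hydrogen after the aldol, and ring closure, helped by the gem-disubstitution at C3, should outrun retro-aldol loss of formaldehyde.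

Step 12
Reactants: 23 (3R)-3-[2-methoxy-4-(methoxymethoxy)-3-(3-methylbut-2-en-1-yl)phenyl]-3,5,7-tris(methoxymethoxy)-6-(3-methylbut-2-en-1-yl)chroman-4-one
Product: 24 (3R)-3,5,7-trihydroxy-3-[4-hydroxy-2-methoxy-3-(3-methylbut-2-en-1-yl)phenyl]-6-(3-methylbut-2-en-1-yl)-2,3-dihydro-4H-chromen-4-one
Conditions: conc. HCl (cat.), MeOH/THF, 40 °C
Reagents that add atoms: none
Why: Acid-catalysed transacetalisation to methanol should remove all four MOM groups, and C3, which has no α-hydrogen, cannot epimerise, so the (R) configuration from step 11 is retained.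

Compound list
1 | 5-fluorobenzene-1,3-diol (5-fluororesorcinol) | Oc1cc(O)cc(F)c1 | starting material
2 | 5-fluoro-2-iodobenzene-1,3-diol | Oc1cc(F)cc(O)c1I | intermediate
3 | 5-fluoro-2-iodo-1,3-bis(methoxymethoxy)benzene | COCOc1cc(F)cc(OCOC)c1I | intermediate
4 | [4-fluoro-2,6-bis(methoxymethoxy)phenyl]lithium (not isolated) | COCOc1cc(F)cc(OCOC)c1[Li] | intermediate
5 | 5-fluoro-1,3-bis(methoxymethoxy)-2-(3-methylbut-2-en-1-yl)benzene | COCOc1cc(F)cc(OCOC)c1CC=C(C)C | intermediate
6 | [6-fluoro-2,4-bis(methoxymethoxy)-3-prenylphenyl]lithium (not isolated) | [Li]c1c(F)cc(OCOC)c(CC=C(C)C)c1OCOC | intermediate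
7 | lithium (dimethylamino)(ArA)methanolate, the DMF adduct (not isolated) | [Li]OC(N(C)C)c1c(F)cc(OCOC)c(CC=C(C)C)c1OCOC | intermediate
8 | 6-fluoro-2,4-bis(methoxymethoxy)-3-(3-methylbut-2-en-1-yl)benzaldehyde | O=Cc1c(F)cc(OCOC)c(CC=C(C)C)c1OCOC | intermediate
9 | 4-hydroxy-2-methoxybenzaldehyde | COc1cc(O)ccc1C=O | starting material
10 | 2-methoxy-4-(methoxymethoxy)benzaldehyde | COCOc1ccc(C=O)c(OC)c1 | intermediate
11 | lithium [2-methoxy-4-(methoxymethoxy)phenyl](4-methylpiperazin-1-yl)methanolate (not isolated) | [Li]OC(N1CCN(C)CC1)c1ccc(OCOC)cc1OC | intermediate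
12 | 3-lithio derivative of 11 (not isolated) | [Li]OC(N1CCN(C)CC1)c1ccc(OCOC)c([Li])c1OC | intermediate
13 | lithium (ArB)(4-methylpiperazin-1-yl)methanolate (not isolated) | [Li]OC(N1CCN(C)CC1)c1ccc(OCOC)c(CC=C(C)C)c1OC | intermediate
14 | 2-methoxy-4-(methoxymethoxy)-3-(3-methylbut-2-en-1-yl)benzaldehyde | COCOc1ccc(C=O)c(OC)c1CC=C(C)C | intermediate
15 | (ArB)(tributylstannyl)methanol, racemic (not isolated) | CCCC[Sn](CCCC)(CCCC)C(O)c1ccc(OCOC)c(CC=C(C)C)c1OC | intermediate
16 | tributyl[(methoxymethoxy)(ArB)methyl]stannane, racemic | CCCC[Sn](CCCC)(CCCC)C(OCOC)c1ccc(OCOC)c(CC=C(C)C)c1OC | intermediate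
17 | [(methoxymethoxy)(ArB)methyl]lithium (not isolated) | [Li]C(OCOC)c1ccc(OCOC)c(CC=C(C)C)c1OC | intermediate
18 | 1-(ArA)-2-(methoxymethoxy)-2-(ArB)ethan-1-ol, diastereomer mixture | OC(c1c(F)cc(OCOC)c(CC=C(C)C)c1OCOC)C(OCOC)c1ccc(OCOC)c(CC=C(C)C)c1OC | intermediate
19 | 1-(ArA)-2-(methoxymethoxy)-2-(ArB)ethan-1-one, racemic | O=C(c1c(F)cc(OCOC)c(CC=C(C)C)c1OCOC)C(OCOC)c1ccc(OCOC)c(CC=C(C)C)c1OC | intermediate
20 | lithium (Z)-enolate of 19 (not isolated) | [Li]O/C(c1c(F)cc(OCOC)c(CC=C(C)C)c1OCOC)=C(\OCOC)c1ccc(OCOC)c(CC=C(C)C)c1OC | intermediate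
21 | (Z)-[1-(ArA)-2-(methoxymethoxy)-2-(ArB)ethenyl]oxytrimethylsilane | C[Si](C)(C)O/C(c1c(F)cc(OCOC)c(CC=C(C)C)c1OCOC)=C(\OCOC)c1ccc(OCOC)c(CC=C(C)C)c1OC | intermediate
22 | (2R)-1-(ArA)-3-hydroxy-2-(methoxymethoxy)-2-(ArB)propan-1-one (not isolated) | COc1c([C@@](OCOC)(CO)C(=O)c2c(F)cc(OCOC)c(CC=C(C)C)c2OCOC)ccc(OCOC)c1CC=C(C)C | intermediate
23 | (3R)-3-(ArB)-3,5,7-tris(methoxymethoxy)-6-(3-methylbut-2-en-1-yl)chroman-4-one | COc1c([C@@]2(OCOC)COc3cc(OCOC)c(CC=C(C)C)c(OCOC)c3C2=O)ccc(OCOC)c1CC=C(C)C | intermediate
24 | (3R)-3,5,7-trihydroxy-3-[4-hydroxy-2-methoxy-3-(3-methylbut-2-en-1-yl)phenyl]-6-(3-methylbut-2-en-1-yl)-2,3-dihydro-4H-chromen-4-one | COc1c([C@@]2(O)COc3cc(O)c(CC=C(C)C)c(O)c3C2=O)ccc(O)c1CC=C(C)C | target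

Total step count: 12. Longest linear sequence: 9 steps (steps 1, 2, 3, 4, 8, 9, 10, 11, 12); the ring B branch (steps 5–7) joins at step 8.

Steps most likely to fail

Step 11. Three processes may spoil it. The hindered, fully substituted enol silane may be protodesilylated faster than it is hydroxymethylated, which returns the ketone to a racemic base-mediated pathway in the second stage. Retro-aldol loss of formaldehyde from the alkoxide may compete with ring closure and erode the enantiomeric purity. The facial selectivity on this substrate class may also be low. The fallback keeps the same two bond formations in one operation but gives up asymmetric catalysis for resolution. Setting out from ketone 19, paraformaldehyde and K2CO3 in DMF (25 → 50 °C) should give, through the racemic hydroxymethyl ketone F1, the racemic tetra-MOM chromanone F2 by direct enolate aldol addition and SNAr closure. Preparative HPLC of F2 on a chiral stationary phase then delivers the (3R)-enantiomer, and the route is rejoined at 23.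

Step 12. Brønsted acid may cyclise the ortho-prenylphenols of rings A and B to chromans, may dehydrate the tertiary benzylic C3 alcohol toward the isoflavone, or may leave the tertiary MOM ether incompletely cleaved. The fallback avoids protic acid by passing through silyl ethers. Setting out from 23, TESOTf and 2,2′-bipyridyl in CH2Cl2 (0 °C → rt, then H2O) should convert the three aryl MOM ethers into aryl triethylsilyl ethers and release the tertiary alcohol through its bipyridinium intermediate, giving the tris(triethylsilyl) ether F3. Buffered fluoride (TBAF, AcOH, THF, 0 °C) then gives 24.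

Step 6. Lithiation may occur at the wrong ring position (C6 next to the masked aldehyde, or C5), or the alkyllithium may attack an incompletely masked aldehyde. The fallback replaces the transient protection by an isolated acetal. Setting out from 10, 1,2-bis(trimethylsilyloxy)ethane with catalytic TMSOTf (CH2Cl2, −78 °C) gives the 1,3-dioxolane F4. Lithiation of F4 with n-BuLi (THF, 0 °C) between OMe and OMOM, followed by CuI and prenyl bromide, gives the prenylated dioxolane F5. Mild hydrolysis (PPTS, acetone/H2O, rt) returns to the route at 14.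

Further compounds
F1 | step 11 | racemic 1-(ArA)-3-hydroxy-2-(methoxymethoxy)-2-(ArB)propan-1-one | COc1c(C(OCOC)(CO)C(=O)c2c(F)cc(OCOC)c(CC=C(C)C)c2OCOC)ccc(OCOC)c1CC=C(C)C
F2 | step 11 | racemic 3-(ArB)-3,5,7-tris(methoxymethoxy)-6-(3-methylbut-2-en-1-yl)chroman-4-one | COc1c(C2(OCOC)COc3cc(OCOC)c(CC=C(C)C)c(OCOC)c3C2=O)ccc(OCOC)c1CC=C(C)C
F3 | step 12 | (3R)-3-hydroxy-3-[2-methoxy-3-(3-methylbut-2-en-1-yl)-4-(triethylsilyloxy)phenyl]-6-(3-methylbut-2-en-1-yl)-5,7-bis(triethylsilyloxy)chroman-4-one | COc1c([C@@]2(O)COc3cc(O[Si](CC)(CC)CC)c(CC=C(C)C)c(O[Si](CC)(CC)CC)c3C2=O)ccc(O[Si](CC)(CC)CC)c1CC=C(C)C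
F4 | step 6 | 2-[2-methoxy-4-(methoxymethoxy)phenyl]-1,3-dioxolane | COCOc1ccc(C2OCCO2)c(OC)c1
F5 | step 6 | 2-[2-methoxy-4-(methoxymethoxy)-3-(3-methylbut-2-en-1-yl)phenyl]-1,3-dioxolane | COCOc1ccc(C2OCCO2)c(OC)c1CC=C(C)C
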